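## Conventions and assumptions

- **Atom numbering.** Labdane numbers are used for the decalin: C1–C10, C17 the methyl on C8, C18 the carboxyl carbon on C4, C19 the 4β-methyl, C20 the methyl on C10. The side chain runs C11–C16, C16 being the butenolide CH–O. The other butenolide carbons are C3′ (methyl-bearing), C2′ (=CH) and C1′ (carbonyl).
- **Assumption 1.** The organocerium addition of step 17 is not expected to be face-selective at C13. Compounds 29–32 are carried as C13 epimer mixtures (the 13R epimer is drawn), because both epimers give the same cation in step 21.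
- **Assumption 2.** The (4S,5S)-dioxaborolane ligand is taken to give the (1S,2R)-stannylcyclopropane 17, by the facial model under which the (4R,5R) ligand gives (1S,2S)-2-phenylcyclopropylmethanol from cinnamyl alcohol. If the sense were opposite, the enantiomeric ligand would be used.
- **Assumption 3.** The same cyclopropane is (1S,2R) while tin is attached and (14R,16R) once C13 replaces tin. Only the CIP priorities change, not the geometry.
- **Assumption 4.** The free hydroxy acid 36 is taken not to relactonise between C18 and O6 at pH 3 in the cold.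

## Analysis of the target

The target 36 is a C25 terpenoid built on a trans-fused decalin (rings A and B) with six ring stereocentres. C4 is quaternary (4β-methyl, 4α-carboxyl C18), C5 carries an α-hydrogen, C6 an equatorial α-hydroxyl, C8 an α-tertiary hydroxyl with an axial β-methyl, C9 the β side chain, and C10 the axial β-methyl. The C5, C6, C9 and C10 configurations are those of the natural labdane larixol (1), so only C4 and C8 have to be created on the ring. The side chain holds an E-trisubstituted alkene (C13=C14) and, two carbons on, the single remote stereocentre C16 (R). C16 is the γ-carbon of a β-methyl butenolide and lies six bonds from C9, so the ring cannot control it.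

Sensitive groups are:
- the 8α-tertiary alcohol, which dehydrates and closes ethers onto C13 cations;
- the 18-acid and 6α-hydroxyl, which sit peri to each other and can lactonise;
- the butenolide γ-hydrogen, which is base-labile.

The difficulties are the E geometry of an alkene whose two C13 substituents (methyl and CH2) differ little, the absolute configuration at C16, and the oxidation of one of two geminal methyl groups on C4. The strategy rests on the segment C13(CH3)=C14–C15–C16(O): this is the homoallyl pattern left when a C13 cyclopropylcarbinyl cation opens its C14–C16 ring bond to a nucleophile arriving at C16. The nucleophile here is the carboxyl oxygen of C1′, held next to C16 by the Z C3′=C2′ bond.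

## Retrosynthetic reasoning

**36 from 34.** The 18-acid, the 6α-hydroxyl and the 8α-hydroxyl are masked in 34 as the 18,6α-lactone and a tertiary acetate. Cutting the lactone C18–O6 bond and the acetate last lets a single hydroxide treatment finish the synthesis. It also keeps the C8 oxygen non-nucleophilic while cations are generated at C13.

**34 from 32 (key disconnection).** The C16–O bond of the butenolide and the C13=C14 π bond are traced back to the C14–C16 σ bond of a trans-cyclopropane and a tertiary C13 carbinol. Cutting here, rather than at C14–C15 or C12–C13, lets one event create the alkene, the C16 stereocentre and the ring, and moves the stereochemical problem to a small cyclopropane. Forward, acid must ionise C13 of 32 and the carboxyl oxygen must displace C14 at C16 with inversion.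

**32 from 14 and 26.** The C13–C14 bond is cut between a methyl ketone and a cyclopropyl nucleophile. This makes the route convergent and leaves the C13 configuration irrelevant. The Z-enoic acid cannot survive an organometallic, so it travels as the silyl ether of the Z-allylic alcohol in 26 and is raised to the acid afterwards (29, 30, 31, 32).

**26 from 17, and 17 from 16, 15 and 20.** The Z C3′=C2′ bond is cut by a syn-carbocupration of ynoate 22, whose ester carbon comes from 20 and whose alkyne carbon comes from the hydroxymethyl carbon of 17. The cyclopropane of 17 is cut to the E-vinylstannane 16 by a reagent-controlled Simmons–Smith reaction, and 16 to prop-2-yn-1-ol (15). Tin serves first as a spectator and then as the source of the nucleophile.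

**14 from 9.** The C18 carbonyl is traced to the unactivated 4α-methyl group. The 6α-oxygen is peri to it, so an alkoxy radical at O6 can abstract a C18 hydrogen through a six-membered transition state, giving ether 12 and then lactone 14. This uses the 6α-hydroxyl that larixol already has and avoids a de novo ring synthesis.

**9 from 1.** The 8α-hydroxyl and axial C17 methyl are traced to the 8(17)-alkene of 1 through α-face epoxide 3 and hydride opening to 4. The methyl ketone comes from oxidative cleavage of the vinyl carbinol (4 to 7). A silyl ether on O6 (2) is needed only so that the tertiary 8-hydroxyl can be acetylated (8) before O6 is freed again (9).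

## Alternatives that were turned down

**Alternative 1: tethered intramolecular Diels–Alder for ring B.**
- Disconnection: C9–C10 and C7–C8 of ring B.
- Forward key step: the vinylcyclohexene ester A2, with a butynedioate tethered through the C18 oxygen, undergoes a thermal cycloaddition to the tricyclic diene lactone A1.
- For: the tether delivers the dienophile to one face, which fixes the quaternary C10 relative to C4. C18 is oxygenated from the start, so no remote C–H oxidation is needed. On this point it is stronger than the chosen route, which spends two steps on C18.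
- Against: A1 is far from the target. Its C5=C6 alkene must become 5α-H and 6α-OH. Its tetrasubstituted C8=C9 enoate must become the 8α-carbinol with a methyl made from an ester and a C9 hydrogen. The C11 lactone carbonyl must be reduced and extended by nine carbons. None of the side-chain problems (E-alkene, C16, butenolide) is addressed.
- Comparison: the chosen route takes C5, C6, C9 and C10 from larixol and puts its new chemistry on the side chain. The cycloaddition route would be much longer and would still need a side-chain solution.

**Alternative 2: samarium ketyl–enoate closure of ring B.**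
- Disconnection: C8–C9.
- Forward key step: SmI2 (divalent samarium), regenerated at a cathode, reduces the methyl ketone of keto enoate A4 to a ketyl that adds to the enoate β-carbon and gives the bicyclic hydroxy ester A3.
- For: the 8α-tertiary alcohol and C9 are set together in the ring-forming step, and the reductant is used catalytically. For C8 this is at least as direct as the epoxidation and reduction used here.
- Against: ring A with its quaternary C10 must first be made in enantiopure form. A3 has a tetrasubstituted C4=C5 alkene from which the C4 quaternary centre, 5α-H and 6α-OH would all have to be made. A3 carries a C3 oxygen that the target lacks. The side chain ends at C12.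
- Comparison: the chosen route avoids all ring construction and offers in return a convergent solution for C13–C1′. The electrochemical step solves a problem that larixol has already solved.

**Alternative 3: methylalumination and epoxide opening.**
- Disconnection: C13–CH3 and C14–C15, with no ring formed.
- Forward key step: Al(CH3)3 with Cp2ZrCl2 (tetravalent zirconium) adds methyl and aluminium syn across the terminal alkyne A6. The derived alkenylalanate opens the enantiopure epoxide A7 to give the E-homoallylic alcohol A5.
- For: the E geometry comes from a syn-carbometalation and is essentially complete, and C16 comes from an epoxide of known configuration. On both points this route is stronger and better precedented than the chosen key step.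
- Against: A6 requires the C13 methyl to be removed from a larixol-derived ketone and put back. The aluminium reagents do not tolerate the lactone or acid, so C18 is carried as a silyl ether of the alcohol and must be oxidised back, and A5 holds three different silyl ethers. The butenolide still has to be built from the ketal and alcohol in several steps after the union.
- Comparison: the chosen strategy forms the alkene, the C16–O bond and the butenolide ring in one operation and keeps C18 at the acid oxidation level. Its cost is an unprecedented step with only moderate expected E control.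

Key step: step 21

## Route

Step 1
Reactants: 1 larixol [(13S)-labda-8(17),14-diene-6α,13-diol]
Product: 2 6-O-triethylsilyl-larixol
Conditions: TESCl, imidazole, DMAP (cat.), DMF, 0 °C → rt
Reagents that add atoms: chlorotriethylsilane, CC[Si](Cl)(CC)CC
Why: Silylation with a chlorosilane and imidazole takes the secondary 6α-hydroxyl and leaves the tertiary allylic 13-hydroxyl free; the ether is needed so that only the 8-hydroxyl is acetylated in step 5.

Step 2
Reactants: 2 6-O-triethylsilyl-larixol
Product: 3 (13S)-8α,17-epoxy-6α-(triethylsilyloxy)labd-14-en-13-ol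
Conditions: mCPBA, NaHCO3, CH2Cl2, 0 °C
Reagents that add atoms: 3-chloroperoxybenzoic acid, OOC(=O)c1cccc(Cl)c1
Why: Prilezhaev epoxidation; the 1,1-disubstituted exocyclic alkene should react ahead of the monosubstituted vinyl group, and the peracid should approach from the α face because the β face is screened by the axial C20 methyl, which sets the C8 oxygen α. The buffer keeps the 13-hydroxyl from opening the epoxide.

Step 3
Reactants: 3 (13S)-8α,17-epoxy-6α-(triethylsilyloxy)labd-14-en-13-ol
Product: 4 (13S)-6α-(triethylsilyloxy)labd-14-ene-8α,13-diol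
Conditions: LiAlH4, THF, 0 °C → reflux
Reagents that add atoms: none
Why: Hydride opens the spiro-epoxide at the unhindered C17 methylene (SN2), so the C8–O bond is untouched and C17 becomes the axial methyl of the 8α-tertiary alcohol; silyl ether and vinyl group are inert.

Step 4
Reactants: 4 (13S)-6α-(triethylsilyloxy)labd-14-ene-8α,13-diol
Product: 7 8α-hydroxy-6α-(triethylsilyloxy)-14,15-dinorlabdan-13-one, via vicinal tetraol 5 (not isolated), via hydroxy aldehyde 6 (not isolated)
Conditions: OsO4 (cat.), NaIO4, 2,6-lutidine, dioxane/H2O, rt
Reagents that add atoms: none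
Why: Lemieux–Johnson cleavage; dihydroxylation of the vinyl group, periodate cleavage of C14–C15 and then of the α-hydroxy aldehyde at C13–C14 leave C13 as the methyl ketone with its original oxygen. The isolated 8-hydroxyl has no vicinal partner and is not cleaved.

Step 5
Reactants: 7 8α-hydroxy-6α-(triethylsilyloxy)-14,15-dinorlabdan-13-one
Product: 8 8α-acetoxy-6α-(triethylsilyloxy)-14,15-dinorlabdan-13-one
Conditions: Ac2O, DMAP, Et3N, toluene, 60 °C
Reagents that add atoms: acetic anhydride, CC(=O)OC(C)=O
Why: DMAP-catalysed acylation reaches hindered tertiary alcohols under basic conditions that spare the silyl ether; the acetate blocks hemiketal formation with the C13 ketone and later keeps O8 from attacking the C13 cation.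

Step 6
Reactants: 8 8α-acetoxy-6α-(triethylsilyloxy)-14,15-dinorlabdan-13-one
Product: 9 8α-acetoxy-6α-hydroxy-14,15-dinorlabdan-13-one
Conditions: HF·pyridine, THF, 0 °C → rt
Reagents that add atoms: none
Why: Fluoride-driven desilylation frees the 6α-hydroxyl; the tertiary acetate and the ketone are stable to buffered HF.

Step 7
Reactants: 9 8α-acetoxy-6α-hydroxy-14,15-dinorlabdan-13-one
Product: 12 8α-acetoxy-6α,18-epoxy-14,15-dinorlabdan-13-one, via hypoiodite 10 (not isolated), via iodo alcohol 11 (not isolated)
Conditions: PhI(OAc)2, I2, cyclohexane, hν (tungsten lamp), 40 °C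
Reagents that add atoms: none
Why: Hypoiodite (Suárez) remote functionalisation; the 6α-alkoxy radical is peri to the equatorial 4α-methyl (C18), far from C19 and C20, and abstracts a C18 hydrogen through a six-membered transition state, after which iodination and displacement by O6 close the tetrahydrofuran. This makes C4 a stereocentre with the oxidised carbon α.

Step 8
Reactants: 12 8α-acetoxy-6α,18-epoxy-14,15-dinorlabdan-13-one
Product: 14 8α-acetoxy-13-oxo-14,15-dinorlabdan-18,6α-olide, via lactol 13 (not isolated)
Conditions: RuCl3·xH2O (cat.), NaIO4, CCl4/MeCN/H2O, rt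
Reagents that add atoms: sodium periodate (oxygen passed on through catalytic RuO4), [Na+].[O-]I(=O)(=O)=O
Why: RuO4 oxidation of a cyclic ether to the lactone; the ether CH2 (C18) should react in preference to the tertiary C6–H, which is axial and shielded by the C19 and C20 methyl groups. Ketone and acetate are inert.

Step 9
Reactants: 15 prop-2-yn-1-ol
Product: 16 (E)-3-(tributylstannyl)prop-2-en-1-ol
Conditions: Bu3SnH, AIBN (cat.), neat, 80 °C
Reagents that add atoms: tributyltin hydride, CCCC[SnH](CCCC)CCCC
Why: Radical hydrostannylation of the terminal alkyne gives mainly the E β-stannyl alkene under equilibrating conditions; the minor Z and 2-stannyl isomers are removed by chromatography.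

Step 10
Reactants: 16 (E)-3-(tributylstannyl)prop-2-en-1-ol
Product: 17 [(1S,2R)-2-(tributylstannyl)cyclopropyl]methanol
Conditions: Et2Zn, CH2I2, DME, CH2Cl2, −10 °C; (4S,5S)-2-butyl-N,N,N′,N′-tetramethyl-1,3,2-dioxaborolane-4,5-dicarboxamide; −10 °C → rt
Reagents that add atoms: diiodomethane (as Zn(CH2I)2), ICI
Why: Charette's dioxaborolane-directed Simmons–Smith cyclopropanation; the allylic zinc alkoxide bound to the chiral boronate receives CH2 on one alkene face, and the stereospecific syn addition keeps tin and CH2OH trans. This step sets both cyclopropane centres and is the source of the C16 configuration.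

Step 11
Reactants: 17 [(1S,2R)-2-(tributylstannyl)cyclopropyl]methanol
Product: 18 (1S,2R)-2-(tributylstannyl)cyclopropane-1-carbaldehyde
Conditions: Dess–Martin periodinane, NaHCO3, CH2Cl2, 0 °C → rt
Reagents that add atoms: none
Why: Buffered Dess–Martin oxidation stops at the aldehyde and tolerates the C–Sn bond; the trans-cyclopropyl aldehyde does not epimerise readily.

Step 12
Reactants: 18 (1S,2R)-2-(tributylstannyl)cyclopropane-1-carbaldehyde
Product: 19 tributyl[(1R,2S)-2-ethynylcyclopropyl]stannane
Conditions: dimethyl (1-diazo-2-oxopropyl)phosphonate, K2CO3, MeOH, 0 °C → rt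
Reagents that add atoms: dimethyl (1-diazo-2-oxopropyl)phosphonate, COP(=O)(OC)C(=[N+]=[N-])C(C)=O
Why: Ohira–Bestmann (Seyferth–Gilbert) homologation turns the aldehyde into the terminal alkyne under mild base; any epimerisation at the ring carbon would give a separable cis diastereomer, not the enantiomer.

Step 13
Reactants: 19 tributyl[(1R,2S)-2-ethynylcyclopropyl]stannane; 20 methyl chloroformate
Product: 22 methyl 3-[(1S,2R)-2-(tributylstannyl)cyclopropyl]prop-2-ynoate, via lithium acetylide 21 (not isolated)
Conditions: LiN(i-Pr)2, THF, −78 °C; then 20, −78 → 0 °C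
Reagents that add atoms: none
Why: Deprotonation of the terminal alkyne with an amide base (no tin–lithium exchange) and C-acylation of the acetylide with the chloroformate give the ynoate; this carbon becomes C1′.

Step 14
Reactants: 22 methyl 3-[(1S,2R)-2-(tributylstannyl)cyclopropyl]prop-2-ynoate
Product: 24 methyl (Z)-3-[(1S,2R)-2-(tributylstannyl)cyclopropyl]but-2-enoate, via alkenylcuprate 23 (not isolated)
Conditions: Me2CuLi (MeLi, CuI), THF, −78 °C; MeOH then aq. NH4Cl at −78 °C
Reagents that add atoms: lithium dimethylcuprate, [Li+].C[Cu-]C
Why: syn-Carbocupration of the ynoate followed by protonation at −78 °C, before the alkenylcuprate can equilibrate, puts methyl and hydrogen cis, so cyclopropyl and ester are cis (Z). This is the geometry that later holds the carboxyl next to C16.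

Step 15
Reactants: 24 methyl (Z)-3-[(1S,2R)-2-(tributylstannyl)cyclopropyl]but-2-enoate
Product: 25 (Z)-3-[(1S,2R)-2-(tributylstannyl)cyclopropyl]but-2-en-1-ol
Conditions: i-Bu2AlH, CH2Cl2, −78 °C; aq. KNaC4H4O6
Reagents that add atoms: none
Why: 1,2-Reduction of the conjugated ester to the allylic alcohol without touching the alkene geometry or the stannane.

Step 16
Reactants: 25 (Z)-3-[(1S,2R)-2-(tributylstannyl)cyclopropyl]but-2-en-1-ol
Product: 26 tert-butyl(dimethyl){[(2Z)-3-[(1S,2R)-2-(tributylstannyl)cyclopropyl]but-2-en-1-yl]oxy}silane
Conditions: TBSCl, imidazole, DMF, rt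
Reagents that add atoms: tert-butylchlorodimethylsilane, CC(C)(C)[Si](C)(C)Cl
Why: Standard silylation of a primary alcohol; the ether masks the future carboxyl through the organometallic step.

Step 17
Reactants: 26 tert-butyl(dimethyl){[(2Z)-3-[(1S,2R)-2-(tributylstannyl)cyclopropyl]but-2-en-1-yl]oxy}silane; 14 8α-acetoxy-13-oxo-14,15-dinorlabdan-18,6α-olide
Product: 29 tertiary cyclopropylcarbinol [14 with C13 converted to C(OH)(CH3) bearing the (14R,16R)-trans-cyclopropane whose C16 carries (Z)-C(CH3)=CH–CH2OTBS; C13 epimers, 13R drawn], via cyclopropyllithium 27 (not isolated), via organocerium reagent 28 (not isolated)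
Conditions: n-BuLi, THF, −78 → −20 °C; CeCl3, THF, −78 °C; then 14, −78 °C
Reagents that add atoms: none
Why: Tin–lithium exchange gives a configurationally stable cyclopropyllithium with retention, and transmetalation to the organocerium gives a weakly basic, oxophilic nucleophile that adds to the methyl ketone without enolising it and faster than to the hindered lactone or tertiary acetate (Imamoto conditions). The C13 configuration is not controlled and does not matter.

Step 18
Reactants: 29 tertiary cyclopropylcarbinol (silyl ether)
Product: 30 Z-allylic alcohol [29 with CH2OTBS converted to CH2OH]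
Conditions: TBAF, AcOH, THF, 0 °C → rt
Reagents that add atoms: none
Why: Buffered fluoride removes the primary silyl ether; acetate, lactone and the acid-sensitive tertiary cyclopropylcarbinol are left intact.

Step 19
Reactants: 30 Z-allylic alcohol
Product: 31 Z-enal [30 with CH2OH converted to CHO]
Conditions: MnO2, CH2Cl2, rt
Reagents that add atoms: none
Why: MnO2 oxidises only the allylic alcohol under neutral conditions, which should preserve the Z geometry and the tertiary alcohol.

Step 20
Reactants: 31 Z-enal
Product: 32 Z-enoic acid [31 with CHO converted to CO2H; (14R,16R)-cyclopropane, 8α-acetate, 18,6α-lactone]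
Conditions: NaClO2, NaH2PO4, 2-methyl-2-butene, t-BuOH/H2O, 0 °C
Reagents that add atoms: sodium chlorite, [Na+].[O-]Cl=O
Why: Pinnick oxidation converts the enal to the acid without isomerising the alkene; the scavenger removes HOCl, and the cold buffered medium is too weakly acidic to ionise C13.

Step 21
Reactants: 32 Z-enoic acid
Product: 34 18,6α-lactone 8-acetate of the target [(13E,16R)-butenolide], via cyclopropylcarbinyl cation 33 (not isolated)
Conditions: TsOH·H2O (10 mol %), (CF3)2CHOH/CH2Cl2, −20 → 0 °C
Reagents that add atoms: none
Why: Proposed new method: protonation of either C13 epimer of 32 and loss of water give the same bisected tertiary cyclopropylcarbinyl cation 33, and because a free cation at the secondary C16 is not expected, the ring should open only as the carboxyl oxygen of C1′ attacks C16 opposite the departing C14–C16 bond (SN2-like), forming the C16–O bond and the C13=C14 alkene in one event. The closest known reactions are the Julia–Johnson cyclopropylcarbinyl-to-homoallyl rearrangement, in which an external halide plays this part and E-trisubstituted homoallylic halides result, and the ring opening of activated cyclopropanes by nucleophiles with inversion. The butenolide closes in a 5-exo-tet mode with the breaking C14–C16 bond outside the new ring; the Z C3′=C2′ bond holds the oxygen within reach of C16, and the trans ring substitution rules out lactonisation onto C13. The C16 configuration is controlled by the (14R,16R)-cyclopropane from step 10 and is transferred with inversion to 16R. The E geometry is controlled by the preferred bisected arrangement of 33, with the C12 chain outside and the C13 methyl over the ring; this preference is expected to be only moderate, so the Z isomer may have to be removed on AgNO3-impregnated silica. Attack at C16 and not at the ring CH2 (C15) is needed, and is favoured because the C14–C16 bond is vicinal to both π systems and because the five-membered closure is faster than the six-membered one. The C8 oxygen is acetylated so that it cannot close an 8,13-ether onto the cation, and the weakly nucleophilic fluorinated solvent limits external capture.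

Step 22
Reactants: 34 18,6α-lactone 8-acetate of the target
Product: 36 target hydroxy acid, via ring-opened hydroxy acid 35 (not isolated)
Conditions: KOH, MeOH/H2O, rt → 60 °C; then 1 M HCl to pH 3, 0 °C → rt
Reagents that add atoms: potassium hydroxide, [K+].[OH-]
Why: Saponification opens the butenolide and the strained 18,6α-lactone at room temperature and cleaves the tertiary acetate on warming; on acidification the Z-γ-hydroxy enoic acid 35 should reclose to the butenolide spontaneously with C16 unchanged, while the hindered 18-acid and 6α-hydroxyl stay open in the cold.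

## Compound list

1 | larixol, (13S)-labda-8(17),14-diene-6α,13-diol | C=C[C@@](C)(O)CC[C@@H]1[C@@]2(C)CCCC(C)(C)[C@@H]2[C@@H](O)CC1=C | starting material
2 | 6-O-triethylsilyl-larixol | C=C[C@@](C)(O)CC[C@@H]1[C@@]2(C)CCCC(C)(C)[C@@H]2[C@@H](O[Si](CC)(CC)CC)CC1=C | intermediate
3 | (13S)-8α,17-epoxy-6α-(triethylsilyloxy)labd-14-en-13-ol | C=C[C@@](C)(O)CC[C@@H]1[C@@]2(C)CCCC(C)(C)[C@@H]2[C@@H](O[Si](CC)(CC)CC)C[C@]13CO3 | intermediate
4 | (13S)-6α-(triethylsilyloxy)labd-14-ene-8α,13-diol | C=C[C@@](C)(O)CC[C@@H]1[C@@]2(C)CCCC(C)(C)[C@@H]2[C@@H](O[Si](CC)(CC)CC)C[C@@]1(C)O | intermediate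
5 | 6α-(triethylsilyloxy)labdane-8α,13,14,15-tetraol (C14 epimers) | OCC(O)[C@@](C)(O)CC[C@@H]1[C@@]2(C)CCCC(C)(C)[C@@H]2[C@@H](O[Si](CC)(CC)CC)C[C@@]1(C)O | intermediate (not isolated)
6 | 8α,13-dihydroxy-6α-(triethylsilyloxy)-15-norlabdan-14-al | O=C[C@@](C)(O)CC[C@@H]1[C@@]2(C)CCCC(C)(C)[C@@H]2[C@@H](O[Si](CC)(CC)CC)C[C@@]1(C)O | intermediate (not isolated)
7 | 8α-hydroxy-6α-(triethylsilyloxy)-14,15-dinorlabdan-13-one | CC(=O)CC[C@@H]1[C@@]2(C)CCCC(C)(C)[C@@H]2[C@@H](O[Si](CC)(CC)CC)C[C@@]1(C)O | intermediate
8 | 8α-acetoxy-6α-(triethylsilyloxy)-14,15-dinorlabdan-13-one | CC(=O)CC[C@@H]1[C@@]2(C)CCCC(C)(C)[C@@H]2[C@@H](O[Si](CC)(CC)CC)C[C@@]1(C)OC(C)=O | intermediate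
9 | 8α-acetoxy-6α-hydroxy-14,15-dinorlabdan-13-one | CC(=O)CC[C@@H]1[C@@]2(C)CCCC(C)(C)[C@@H]2[C@@H](O)C[C@@]1(C)OC(C)=O | intermediate
10 | 6α-O-iodo derivative (hypoiodite) of 9 | CC(=O)CC[C@@H]1[C@@]2(C)CCCC(C)(C)[C@@H]2[C@@H](OI)C[C@@]1(C)OC(C)=O | intermediate (not isolated)
11 | 8α-acetoxy-6α-hydroxy-18-iodo-14,15-dinorlabdan-13-one | CC(=O)CC[C@@H]1[C@@]2(C)CCC[C@@](C)(CI)[C@@H]2[C@@H](O)C[C@@]1(C)OC(C)=O | intermediate (not isolated)
12 | 8α-acetoxy-6α,18-epoxy-14,15-dinorlabdan-13-one | CC(=O)CC[C@@H]1[C@@]2(C)CCC[C@@](C)(CO3)[C@@H]2[C@@H]3C[C@@]1(C)OC(C)=O | intermediate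
13 | 8α-acetoxy-6α,18-epoxy-18-hydroxy-14,15-dinorlabdan-13-one (lactol, C18 epimers) | CC(=O)CC[C@@H]1[C@@]2(C)CCC[C@@](C)(C(O)O3)[C@@H]2[C@@H]3C[C@@]1(C)OC(C)=O | intermediate (not isolated)
14 | 8α-acetoxy-13-oxo-14,15-dinorlabdan-18,6α-olide | CC(=O)CC[C@@H]1[C@@]2(C)CCC[C@@](C)(C(=O)O3)[C@@H]2[C@@H]3C[C@@]1(C)OC(C)=O | intermediate
15 | prop-2-yn-1-ol | C#CCO | starting material
16 | (E)-3-(tributylstannyl)prop-2-en-1-ol | OC/C=C/[Sn](CCCC)(CCCC)CCCC | intermediate
17 | [(1S,2R)-2-(tributylstannyl)cyclopropyl]methanol | OC[C@@H]1C[C@H]1[Sn](CCCC)(CCCC)CCCC | intermediate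
18 | (1S,2R)-2-(tributylstannyl)cyclopropane-1-carbaldehyde | O=C[C@@H]1C[C@H]1[Sn](CCCC)(CCCC)CCCC | intermediate
19 | tributyl[(1R,2S)-2-ethynylcyclopropyl]stannane | C#C[C@@H]1C[C@H]1[Sn](CCCC)(CCCC)CCCC | intermediate
20 | methyl chloroformate | COC(Cl)=O | starting material
21 | lithium acetylide of 19 | [Li]C#C[C@@H]1C[C@H]1[Sn](CCCC)(CCCC)CCCC | intermediate (not isolated)
22 | methyl 3-[(1S,2R)-2-(tributylstannyl)cyclopropyl]prop-2-ynoate | COC(=O)C#C[C@@H]1C[C@H]1[Sn](CCCC)(CCCC)CCCC | intermediate
23 | lithium alkenyl(methyl)cuprate from syn addition to 22 (Cu on C2′, cis to the new methyl) | [Li+].COC(=O)/C([Cu-]C)=C(C)\[C@@H]1C[C@H]1[Sn](CCCC)(CCCC)CCCC | intermediate (not isolated)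
24 | methyl (Z)-3-[(1S,2R)-2-(tributylstannyl)cyclopropyl]but-2-enoate | COC(=O)/C=C(C)\[C@@H]1C[C@H]1[Sn](CCCC)(CCCC)CCCC | intermediate
25 | (Z)-3-[(1S,2R)-2-(tributylstannyl)cyclopropyl]but-2-en-1-ol | OC/C=C(C)\[C@@H]1C[C@H]1[Sn](CCCC)(CCCC)CCCC | intermediate
26 | tert-butyl(dimethyl){[(2Z)-3-[(1S,2R)-2-(tributylstannyl)cyclopropyl]but-2-en-1-yl]oxy}silane | CC(C)(C)[Si](C)(C)OC/C=C(C)\[C@@H]1C[C@H]1[Sn](CCCC)(CCCC)CCCC | intermediate
27 | trans-cyclopropyllithium from 26 (configuration retained) | CC(C)(C)[Si](C)(C)OC/C=C(C)\[C@@H]1C[C@H]1[Li] | intermediate (not isolated)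
28 | cyclopropylcerium dichloride from 27 | CC(C)(C)[Si](C)(C)OC/C=C(C)\[C@@H]1C[C@H]1[Ce](Cl)Cl | intermediate (not isolated)
29 | tertiary cyclopropylcarbinol, TBS ether, 8α-acetate, 18,6α-lactone (C13 epimers, 13R drawn; 14R,16R) | CC(C)(C)[Si](C)(C)OC/C=C(C)\[C@@H]1C[C@H]1[C@](C)(O)CC[C@@H]1[C@@]2(C)CCC[C@@](C)(C(=O)O3)[C@@H]2[C@@H]3C[C@@]1(C)OC(C)=O | intermediate
30 | Z-allylic alcohol, 13-carbinol, 8α-acetate, 18,6α-lactone (C13 epimers) | OC/C=C(C)\[C@@H]1C[C@H]1[C@](C)(O)CC[C@@H]1[C@@]2(C)CCC[C@@](C)(C(=O)O3)[C@@H]2[C@@H]3C[C@@]1(C)OC(C)=O | intermediate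
31 | Z-enal, 13-carbinol, 8α-acetate, 18,6α-lactone (C13 epimers) | O=C/C=C(C)\[C@@H]1C[C@H]1[C@](C)(O)CC[C@@H]1[C@@]2(C)CCC[C@@](C)(C(=O)O3)[C@@H]2[C@@H]3C[C@@]1(C)OC(C)=O | intermediate
32 | Z-enoic acid, (14R,16R)-cyclopropyl 13-carbinol, 8α-acetate, 18,6α-lactone (C13 epimers; key-step precursor) | OC(=O)/C=C(C)\[C@@H]1C[C@H]1[C@](C)(O)CC[C@@H]1[C@@]2(C)CCC[C@@](C)(C(=O)O3)[C@@H]2[C@@H]3C[C@@]1(C)OC(C)=O | intermediate
33 | C13 cyclopropylcarbinyl cation from 32 | OC(=O)/C=C(C)\[C@@H]1C[C@H]1[C+](C)CC[C@@H]1[C@@]2(C)CCC[C@@](C)(C(=O)O3)[C@@H]2[C@@H]3C[C@@]1(C)OC(C)=O | intermediate (not isolated)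
34 | 18,6α-lactone 8-acetate of the target, (13E,16R)-butenolide (key-step product) | CC1=CC(=O)O[C@@H]1C/C=C(\C)CC[C@@H]1[C@@]2(C)CCC[C@@](C)(C(=O)O3)[C@@H]2[C@@H]3C[C@@]1(C)OC(C)=O | intermediate
35 | ring-opened (2′Z,13E,16R)-16-hydroxy diacid (formed as its potassium salt) | OC(=O)/C=C(C)\[C@H](O)C/C=C(\C)CC[C@@H]1[C@@]2(C)CCC[C@@](C)(C(=O)O)[C@@H]2[C@@H](O)C[C@@]1(C)O | intermediate (not isolated)
36 | target, CNP0387770.1 | CC1=CC(=O)O[C@@H]1C/C=C(\C)CC[C@@H]1[C@@]2(C)CCC[C@@](C)(C(=O)O)[C@@H]2[C@@H](O)C[C@@]1(C)O | target

## Step count and risk

Total steps: 22 (8 on the decalin, 8 on the cyclopropane, 6 after the union).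
Longest linear sequence: 14 steps (steps 1–8 then 17–22; the branch 9–16 then 17–22 is equally long).

**Step 21 (key step).** The cation may be captured at the ring methylene C15 to give a six-membered lactone, or it may lose a proton to give vinylcyclopropanes that return slowly. The E/Z preference may be small, because methyl and the C12 methylene differ little in size. If the ring opens ahead of C–O bond formation, the stereochemical transfer to C16 would be eroded. Fallback by known reactions, from 14 back to 34, which keeps the cyclopropylcarbinyl logic but sets C16 by a catalyst: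
- Addition of c-C3H5MgBr with CeCl3 to 14 gives the unsubstituted cyclopropyl carbinol F1.
- MgBr2·OEt2 in ether (Julia–Johnson opening) gives the E-homoallylic bromide F2, freed from its Z isomer on AgNO3-impregnated silica.
- Me3NO in DMSO (Ganem oxidation) gives the aldehyde F3, which is used at once because its alkene can move into conjugation.
- Me2Zn with the ProPhenol ligand adds methyl propiolate to F3 to give the (16R)-4-hydroxy-2-ynoate F4.
- Me2CuLi at −78 °C adds syn to F4, and the product lactonises on work-up to 34.

**Step 7.** Iodine-based side reactions are the most likely problem: iodination next to the ketone, over-oxidation at C18, or incomplete closure of the iodo alcohol. Hydrogen abstraction at a site other than C18 is less likely on geometric grounds. Fallback from 9 to 14 without iodine: NOCl in pyridine gives the 6α-nitrite F5. Photolysis (Barton reaction) and tautomerisation give the C18 oxime F6. Aqueous NaHSO3 releases the lactol 13, and Dess–Martin periodinane oxidises it to 14.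

**Step 17.** Tin–lithium exchange on a cyclopropylstannane may be slow at temperatures low enough to spare the allylic silyl ether, and leftover n-BuLi would add to 14. Enolisation of 14 or attack at the strained lactone would also lower conversion. Fallback from 26 to 27: iododestannylation with I2 in CH2Cl2 at 0 °C (retention) gives the cyclopropyl iodide F7. Iodine–lithium exchange with t-BuLi (2 equiv) in ether at −78 °C gives 27 cleanly in the cold, and the route continues through 28 to 29.

**Step 22.** The tertiary acetate needs warm alkali. Before the butenolide has opened, hydroxide may remove its γ-hydrogen, which would epimerise C16 or move the double bond. On acidification the 18-acid may relactonise onto O6. Fallback from 32 to 36: the lactone and acetate are hydrolysed with KOH before the butenolide exists, giving the fully deprotected acid F8. The acid conditions of step 21 applied to F8 then give 36 directly. The price is a free 8α-hydroxyl that can trap the C13 cation as a cyclic ether. That ether is itself a tertiary cyclopropylcarbinyl ether and is expected to re-ionise under the same conditions.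

## Further compounds

F1 | step 21 | 13-cyclopropyl-13-hydroxy derivative of 14 (C13 epimers) | CC(O)(C1CC1)CC[C@@H]1[C@@]2(C)CCC[C@@](C)(C(=O)O3)[C@@H]2[C@@H]3C[C@@]1(C)OC(C)=O
F2 | step 21 | (13E)-16-bromo homoallylic bromide, 8α-acetate, 18,6α-lactone | BrCC/C=C(\C)CC[C@@H]1[C@@]2(C)CCC[C@@](C)(C(=O)O3)[C@@H]2[C@@H]3C[C@@]1(C)OC(C)=O
F3 | step 21 | (13E)-16-aldehyde, 8α-acetate, 18,6α-lactone | O=CC/C=C(\C)CC[C@@H]1[C@@]2(C)CCC[C@@](C)(C(=O)O3)[C@@H]2[C@@H]3C[C@@]1(C)OC(C)=O
F4 | step 21 | methyl (16R,13E)-16-hydroxy-2′-ynoate, 8α-acetate, 18,6α-lactone | COC(=O)C#C[C@H](O)C/C=C(\C)CC[C@@H]1[C@@]2(C)CCC[C@@](C)(C(=O)O3)[C@@H]2[C@@H]3C[C@@]1(C)OC(C)=O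
F5 | step 7 | 6α-nitrite ester of 9 | CC(=O)CC[C@@H]1[C@@]2(C)CCCC(C)(C)[C@@H]2[C@@H](ON=O)C[C@@]1(C)OC(C)=O
F6 | step 7 | 8α-acetoxy-6α-hydroxy-13-oxo-14,15-dinorlabdan-18-al oxime | CC(=O)CC[C@@H]1[C@@]2(C)CCC[C@@](C)(C=NO)[C@@H]2[C@@H](O)C[C@@]1(C)OC(C)=O
F7 | step 17 | trans-cyclopropyl iodide corresponding to 26 | CC(C)(C)[Si](C)(C)OC/C=C(C)\[C@@H]1C[C@H]1I
F8 | step 22 | fully deprotected Z-enoic acid: 6α,8α,13-triol 18-acid with the (14R,16R)-cyclopropane (C13 epimers) | OC(=O)/C=C(C)\[C@@H]1C[C@H]1[C@](C)(O)CC[C@@H]1[C@@]2(C)CCC[C@@](C)(C(=O)O)[C@@H]2[C@@H](O)C[C@@]1(C)O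
A1 | alternative 1 | tricyclic diene lactone with quaternary C10 | O=C1OC[C@]2(C)CCC[C@]3(C)C1=C(C(=O)OC)CC=C23
A2 | alternative 1 | vinylcyclohexene with a butynedioate tethered through the C18 oxygen | COC(=O)C#CC(=O)OC[C@]1(C)CCCC(C)=C1C=C
A3 | alternative 2 | bicyclic 8α-hydroxy C9 acetate ester | COC(=O)C[C@@H]1[C@@]2(C)CC[C@@H](O[Si](C)(C)C(C)(C)C)C(C)=C2CC[C@@]1(C)O
A4 | alternative 2 | monocyclic keto enoate | COC(=O)/C=C/[C@@]1(C)CC[C@@H](O[Si](C)(C)C(C)(C)C)C(C)=C1CCC(C)=O
A5 | alternative 3 | E-homoallylic alcohol with ketal-masked methyl ketone | C/C(CC[C@@H]1[C@@]2(C)CCC[C@@](C)(CO[Si](C)(C)C(C)(C)C)[C@@H]2[C@@H](O[Si](C)(C)C(C)(C)C)C[C@@]1(C)O[Si](CC)(CC)CC)=C\C[C@@H](O)C1(C)OCCO1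
A6 | alternative 3 | terminal alkyne on the tris-silylated decalin | C#CCC[C@@H]1[C@@]2(C)CCC[C@@](C)(CO[Si](C)(C)C(C)(C)C)[C@@H]2[C@@H](O[Si](C)(C)C(C)(C)C)C[C@@]1(C)O[Si](CC)(CC)CC
A7 | alternative 3 | 2-methyl-2-(oxiran-2-yl)-1,3-dioxolane, single enantiomer | C1O[C@H]1C1(C)OCCO1
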